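**Plan**
The benzene-1,3-diol ring carries oxygen on C1 and C3 and the C17 chain on C5, so C1, C3 and C5 are the carbonyl carbons of a folded polyketide chain. Putting a carboxyl carbon back on C4 turns the ring into a masked 3,5,7-triketo acid, diketo-dioxinone 18.
Retrosynthetic cuts on the ring: bond C4–C5 (aldol aromatization of 18), then bond C5–C6 (Claisen acylation of keto-dioxinone 16 by the C18 acyl donor 13), then bond C1–C2 (acetylation of dioxinone 14).
Cuts in the chain: C8'=C9' (Wittig reaction of aldehyde 7 with the ylide of 9), C14'=C15' (semihydrogenation of an alkyne), C13'–C14' (acetylide opening of epoxide 2).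
Forward order: the chain is assembled first, then joined to the dioxinone, then the only ring closes in step 10, and CO2 and the silyl group are removed last.
Stereochemistry: C12' (S) is bought with (S)-1,2-epoxy-5-hexene and its C–O bond is never broken. 8'Z comes from the Wittig reaction and 14'Z from syn-hydrogenation.

Key step: step 10

Remark: 18 is drawn as its triketo tautomer although it should be largely enolized in solution; the tautomers interconvert under the conditions of step 10.

**Step 1**
Reactants: 1 but-1-yne; 2 (2S)-2-(but-3-en-1-yl)oxirane [(S)-1,2-epoxy-5-hexene]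
Product: 4 (5S)-dec-1-en-7-yn-5-ol, via but-1-ynyllithium 3 (not isolated)
Conditions: 1 (1.5 equiv), n-BuLi, THF, −78 °C; BF3·OEt2; then 2, −78 °C; H2O quench
Reagents that add atoms: none
Why: Yamaguchi–Hirao alkynylation, in which the BF3-activated epoxide is opened by the acetylide in an SN2 reaction at the unsubstituted CH2, so the C–O bond of the stereocentre is never broken and the (S)-configuration of 2 is carried into 4.

**Step 2**
Reactants: 4 (5S)-dec-1-en-7-yn-5-ol
Product: 5 tert-butyl{[(5S)-dec-1-en-7-yn-5-yl]oxy}dimethylsilane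
Conditions: TBSCl, imidazole, DMF, rt
Reagents that add atoms: tert-butyldimethylsilyl chloride, CC(C)(C)[Si](C)(C)Cl
Why: Imidazole-promoted silylation masks the only O–H before the ylide and dianion steps and does not touch the stereocentre.

**Step 3**
Reactants: 5 tert-butyl{[(5S)-dec-1-en-7-yn-5-yl]oxy}dimethylsilane
Product: 7 (4S)-4-(tert-butyldimethylsilyloxy)non-6-ynal, via secondary ozonide 6 (not isolated)
Conditions: O3, CH2Cl2, −78 °C (Sudan Red 7B as end-point indicator); then PPh3, −78 °C to rt
Reagents that add atoms: ozone, [O-][O+]=O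
Why: Ozonolysis with reductive work-up cleaves the terminal alkene, which adds ozone far faster than the internal alkyne, so the triple bond survives as an ozone-stable placeholder for the later 14'Z-alkene.

**Step 4**
Reactants: 8 9-bromononanoic acid
Product: 9 (8-carboxyoctyl)triphenylphosphonium bromide
Conditions: PPh3, MeCN, reflux
Reagents that add atoms: triphenylphosphine, c1ccc(cc1)P(c1ccccc1)c1ccccc1
Why: SN2 quaternization of triphenylphosphine by the primary bromide gives the phosphonium salt, with the carboxylic acid as a spectator.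

**Step 5**
Reactants: 9 (8-carboxyoctyl)triphenylphosphonium bromide; 7 (4S)-4-(tert-butyldimethylsilyloxy)non-6-ynal
Product: 11 (9Z,13S)-13-(tert-butyldimethylsilyloxy)octadec-9-en-15-ynoic acid, via phosphonium ylide 10 (not isolated)
Conditions: 9 (1.3 equiv), NaN(SiMe3)2 (2.5 equiv), THF, −78 to 0 °C; then 7, −78 °C to rt; 1 M HCl to pH 4
Reagents that add atoms: none
Why: Wittig olefination of a non-stabilized ylide under lithium-free conditions passes through the kinetically favoured cis-oxaphosphetane and should give the 9Z-alkene, with the second equivalent of base holding the carboxyl group as its unreactive sodium salt.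

**Step 6**
Reactants: 11 (9Z,13S)-13-(tert-butyldimethylsilyloxy)octadec-9-en-15-ynoic acid
Product: 12 (9Z,13S,15Z)-13-(tert-butyldimethylsilyloxy)octadeca-9,15-dienoic acid
Conditions: H2 (1 atm), Pd/CaCO3 poisoned with Pb(OAc)2 (Lindlar catalyst), quinoline, EtOAc, rt
Reagents that add atoms: none
Why: Lindlar semihydrogenation adds H2 syn to the alkyne on the poisoned palladium surface and stops at the Z-alkene, while the existing disubstituted 9Z-alkene and the silyl ether are inert.

**Step 7**
Reactants: 12 (9Z,13S,15Z)-13-(tert-butyldimethylsilyloxy)octadeca-9,15-dienoic acid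
Product: 13 1-[(9Z,13S,15Z)-13-(tert-butyldimethylsilyloxy)octadeca-9,15-dienoyl]-1H-benzotriazole
Conditions: 1H-benzotriazole, DCC, CH2Cl2, 0 °C to rt
Reagents that add atoms: 1H-benzotriazole, c1ccc2[nH]nnc2c1
Why: Carbodiimide-mediated N-acylation of benzotriazole under neutral conditions gives a storable N-acylbenzotriazole, an acyl donor suited to C-acylation of enolates, without exposing the silyl ether to acid.

**Step 8**
Reactants: 14 2,2,6-trimethyl-4H-1,3-dioxin-4-one
Product: 16 2,2-dimethyl-6-(2-oxopropyl)-4H-1,3-dioxin-4-one, via lithium dienolate 15 (not isolated)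
Conditions: 14 (2 equiv), LiN(SiMe3)2 (2 equiv), THF, −78 °C; AcCl (1 equiv); 1 M HCl
Reagents that add atoms: acetyl chloride, CC(=O)Cl
Why: Claisen-type C-acylation of the vinylogous ester dienolate at its γ-carbon (the former C6 methyl) by acetyl chloride, with the second equivalent of dienolate taking up the acidic proton of the β-keto product.

**Step 9**
Reactants: 16 2,2-dimethyl-6-(2-oxopropyl)-4H-1,3-dioxin-4-one; 13 1-[(9Z,13S,15Z)-13-(tert-butyldimethylsilyloxy)octadeca-9,15-dienoyl]-1H-benzotriazole
Product: 18 6-[(12Z,16S,18Z)-16-(tert-butyldimethylsilyloxy)-2,4-dioxohenicosa-12,18-dienyl]-2,2-dimethyl-4H-1,3-dioxin-4-one, via dilithium dianion 17 (not isolated)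
Conditions: 16 (2.2 equiv), LiN(iPr)2 (4.4 equiv), THF, −78 to −40 °C; then 13, −78 °C; 1 M HCl to pH 3, 0 °C
Reagents that add atoms: none
Why: Claisen acylation of a dicarbonyl dianion, which reacts at its last-formed and most basic terminal carbanion (Weiler dianion regiochemistry), so the acyl group of 13 is delivered to the methyl carbon of 16 with loss of benzotriazolide, and the excess dianion absorbs the acidic proton of 18.

**Step 10**
Reactants: 18 6-[(12Z,16S,18Z)-16-(tert-butyldimethylsilyloxy)-2,4-dioxohenicosa-12,18-dienyl]-2,2-dimethyl-4H-1,3-dioxin-4-one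
Product: 20 5-[(8Z,12S,14Z)-12-(tert-butyldimethylsilyloxy)heptadeca-8,14-dienyl]-7-hydroxy-2,2-dimethyl-4H-1,3-benzodioxin-4-one, via cyclic aldol adduct 19 (not isolated)
Conditions: Et3N (5 equiv), CH2Cl2, rt
Reagents that add atoms: none
Why: Et3N reversibly deprotonates the side-chain C1 methylene between the dioxinone and the C2 ketone, the resulting vinylogous enolate attacks through dioxinone C5 the C4 ketone carbon that bears the long chain, and cyclic aldol 19 then loses water (E1cB) and tautomerizes at the former C2 ketone to the phenol. The closest known reaction type is the amine-promoted aldol aromatization of diketo-dioxinones to acetonide-masked resorcylates, the laboratory counterpart of the tetraketide cyclization of alkylresorcinol synthases. The one new ring, the benzene ring, closes in a Baldwin-favoured 6-(enolexo)-exo-trig mode with formation of one C–C bond. No stereocentre is created, because the carbinol of 19 disappears on dehydration, and the C16 silyl ether centre and both Z-alkenes are separated from every carbonyl by at least seven saturated carbons, so a tertiary amine at room temperature cannot epimerize or isomerize them. The selectivity needed is the aldol mode (dioxinone C5 onto the C4 ketone) over a Claisen-type closure of C3 onto the lactone carbonyl or O-cyclization to a pyranone; the first is secured by geometry, since the side chain and the lactone carbonyl are held trans across the endocyclic C5=C6 bond and cannot span a six-membered ring, the second by the mild base and by irreversible aromatization, which drains reversible hemiketal formation.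

**Step 11**
Reactants: 20 5-[(8Z,12S,14Z)-12-(tert-butyldimethylsilyloxy)heptadeca-8,14-dienyl]-7-hydroxy-2,2-dimethyl-4H-1,3-benzodioxin-4-one
Product: 22 5-[(8Z,12S,14Z)-12-(tert-butyldimethylsilyloxy)heptadeca-8,14-dienyl]benzene-1,3-diol, via resorcylic acid 21 (not isolated)
Conditions: KOH (aq.), 1,4-dioxane, 80 °C; 1 M HCl to pH 3, 0 °C; then toluene, 110 °C
Reagents that add atoms: none
Why: Saponification opens the acetonide-type aryl ester with loss of acetone, and the freed 6-alkyl-2,4-dihydroxybenzoic acid undergoes the thermal protodecarboxylation typical of β-resorcylic acids (ipso-protonation ortho and para to the hydroxyls), leaving C–H at the ring position next to the chain.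

**Step 12**
Reactants: 22 5-[(8Z,12S,14Z)-12-(tert-butyldimethylsilyloxy)heptadeca-8,14-dienyl]benzene-1,3-diol
Product: 23 5-[(8Z,12S,14Z)-12-hydroxyheptadeca-8,14-dien-1-yl]benzene-1,3-diol
Conditions: TBAF, AcOH, THF, rt
Reagents that add atoms: none
Why: Fluoride-mediated desilylation, driven by the strong Si–F bond, cleaves only the Si–O bond so that the C12' configuration is retained, and the acetic acid buffer keeps the resorcinol protonated and safe from oxidation.

**Compound list**
1 | but-1-yne | CCC#C | starting material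
2 | (2S)-2-(but-3-en-1-yl)oxirane, (S)-1,2-epoxy-5-hexene | C=CCC[C@H]1CO1 | starting material
3 | but-1-ynyllithium (not isolated) | [Li]C#CCC | intermediate
4 | (5S)-dec-1-en-7-yn-5-ol | C=CCC[C@H](O)CC#CCC | intermediate
5 | tert-butyl{[(5S)-dec-1-en-7-yn-5-yl]oxy}dimethylsilane | C=CCC[C@H](O[Si](C)(C)C(C)(C)C)CC#CCC | intermediate
6 | 3-[(3S)-3-(tert-butyldimethylsilyloxy)oct-5-yn-1-yl]-1,2,4-trioxolane, secondary ozonide, both epimers at the ring carbon (not isolated) | CCC#CC[C@@H](O[Si](C)(C)C(C)(C)C)CCC1OCOO1 | intermediate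
7 | (4S)-4-(tert-butyldimethylsilyloxy)non-6-ynal | CCC#CC[C@@H](O[Si](C)(C)C(C)(C)C)CCC=O | intermediate
8 | 9-bromononanoic acid | OC(=O)CCCCCCCCBr | starting material
9 | (8-carboxyoctyl)triphenylphosphonium bromide | [Br-].OC(=O)CCCCCCCC[P+](c1ccccc1)(c1ccccc1)c1ccccc1 | intermediate
10 | sodium 9-(triphenyl-λ5-phosphanylidene)nonanoate, phosphonium ylide (not isolated) | [Na+].[O-]C(=O)CCCCCCCC=P(c1ccccc1)(c1ccccc1)c1ccccc1 | intermediate
11 | (9Z,13S)-13-(tert-butyldimethylsilyloxy)octadec-9-en-15-ynoic acid | CCC#CC[C@@H](O[Si](C)(C)C(C)(C)C)CC/C=C\CCCCCCCC(=O)O | intermediate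
12 | (9Z,13S,15Z)-13-(tert-butyldimethylsilyloxy)octadeca-9,15-dienoic acid | CC/C=C\C[C@@H](O[Si](C)(C)C(C)(C)C)CC/C=C\CCCCCCCC(=O)O | intermediate
13 | 1-[(9Z,13S,15Z)-13-(tert-butyldimethylsilyloxy)octadeca-9,15-dienoyl]-1H-benzotriazole | CC/C=C\C[C@@H](O[Si](C)(C)C(C)(C)C)CC/C=C\CCCCCCCC(=O)n1nnc2ccccc12 | intermediate
14 | 2,2,6-trimethyl-4H-1,3-dioxin-4-one | CC1=CC(=O)OC(C)(C)O1 | starting material
15 | lithium dienolate of 14, lithium 2,2-dimethyl-6-methylidene-6H-1,3-dioxin-4-olate (not isolated) | C=C1C=C(O[Li])OC(C)(C)O1 | intermediate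
16 | 2,2-dimethyl-6-(2-oxopropyl)-4H-1,3-dioxin-4-one | CC(=O)CC1=CC(=O)OC(C)(C)O1 | intermediate
17 | dilithium dianion of 16, deprotonated at the ring-side CH2 and at the methyl group (not isolated) | [Li]OC(=C)C=C1C=C(O[Li])OC(C)(C)O1 | intermediate
18 | 6-[(12Z,16S,18Z)-16-(tert-butyldimethylsilyloxy)-2,4-dioxohenicosa-12,18-dienyl]-2,2-dimethyl-4H-1,3-dioxin-4-one | CC/C=C\C[C@@H](O[Si](C)(C)C(C)(C)C)CC/C=C\CCCCCCCC(=O)CC(=O)CC1=CC(=O)OC(C)(C)O1 | intermediate
19 | 5-[(8Z,12S,14Z)-12-(tert-butyldimethylsilyloxy)heptadeca-8,14-dienyl]-5-hydroxy-2,2-dimethyl-5,8-dihydro-4H-1,3-benzodioxine-4,7(6H)-dione, cyclic aldol adduct, both C5 epimers (not isolated) | CC/C=C\C[C@@H](O[Si](C)(C)C(C)(C)C)CC/C=C\CCCCCCCC1(O)CC(=O)CC2=C1C(=O)OC(C)(C)O2 | intermediate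
20 | 5-[(8Z,12S,14Z)-12-(tert-butyldimethylsilyloxy)heptadeca-8,14-dienyl]-7-hydroxy-2,2-dimethyl-4H-1,3-benzodioxin-4-one | CC/C=C\C[C@@H](O[Si](C)(C)C(C)(C)C)CC/C=C\CCCCCCCc1cc(O)cc2OC(C)(C)OC(=O)c12 | intermediate
21 | 2,4-dihydroxy-6-[(8Z,12S,14Z)-12-(tert-butyldimethylsilyloxy)heptadeca-8,14-dienyl]benzoic acid (not isolated) | CC/C=C\C[C@@H](O[Si](C)(C)C(C)(C)C)CC/C=C\CCCCCCCc1cc(O)cc(O)c1C(=O)O | intermediate
22 | 5-[(8Z,12S,14Z)-12-(tert-butyldimethylsilyloxy)heptadeca-8,14-dienyl]benzene-1,3-diol | CC/C=C\C[C@@H](O[Si](C)(C)C(C)(C)C)CC/C=C\CCCCCCCc1cc(O)cc(O)c1 | intermediate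
23 | 5-[(8Z,12S,14Z)-12-hydroxyheptadeca-8,14-dien-1-yl]benzene-1,3-diol | CC/C=C\C[C@@H](O)CC/C=C\CCCCCCCc1cc(O)cc(O)c1 | target

**Step count**
Total: 12 steps. Longest linear sequence: 10 steps (1, 2, 3, 5, 6, 7, 9, 10, 11, 12); steps 4 and 8 prepare the two side fragments.

**Steps most likely to fail**

Step 9. The risks are proton transfer from the newly formed, more acidic diketone to unreacted dianion, O-acylation of the enolate oxygens, and partial cyclization during the acidic quench. All of these consume the valuable acyl donor. The fallback sets out from acid 12 and returns at 18, and makes the C–C bond by carbonyl addition instead of acyl substitution. LiAlH4 (THF, 0 °C to rt) would reduce 12 to (9Z,13S,15Z)-13-(tert-butyldimethylsilyloxy)octadeca-9,15-dien-1-ol F1. Dess–Martin periodinane (CH2Cl2, NaHCO3) would oxidize this to (9Z,13S,15Z)-13-(tert-butyldimethylsilyloxy)octadeca-9,15-dienal F2. Aldol addition of dianion 17 to F2 at −78 °C would give 6-[(12Z,16S,18Z)-16-(tert-butyldimethylsilyloxy)-4-hydroxy-2-oxohenicosa-12,18-dienyl]-2,2-dimethyl-4H-1,3-dioxin-4-one F3 as a mixture of C4 epimers, whose alkoxide cannot quench the dianion. A second Dess–Martin oxidation would turn the carbinol into the ketone of 18.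

Step 5. The risks are leakage to the 9E-isomer through equilibration of the oxaphosphetane, which would leave geometric isomers of a long-chain acid that are hard to separate, and enolization of aldehyde 7 by the basic ylide. The fallback sets out from 7 and returns at 12, and draws both double bonds from alkynes, whose geometry is fixed by syn-hydrogenation. Aldehyde 7 would be homologated with dimethyl (1-diazo-2-oxopropyl)phosphonate and K2CO3 in MeOH (Ohira–Bestmann alkynylation) to tert-butyl{[(5S)-deca-1,7-diyn-5-yl]oxy}dimethylsilane F4. Its lithium acetylide (n-BuLi, THF, −78 °C) would be alkylated with lithium 8-bromooctanoate in THF/DMPU to (13S)-13-(tert-butyldimethylsilyloxy)octadeca-9,15-diynoic acid F5. Semihydrogenation of both triple bonds under the conditions of step 6 would then deliver 12 directly.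

Step 11. The risk is slow, incomplete opening of the lactone carbonyl, which is flanked by the C5 chain and deactivated by the C7 phenoxide, in a hot two-phase alkaline medium that dissolves the lipophilic substrate poorly. Prolonged heating could also cost the silyl ether or oxidize the electron-rich ring in air. The fallback sets out from 20 and returns at 22, and replaces saponification by alcoholysis and neutral ester cleavage. Sodium allyloxide (NaH, allyl alcohol, THF, 0 to 50 °C) would open 20 in homogeneous solution to prop-2-en-1-yl 2,4-dihydroxy-6-[(8Z,12S,14Z)-12-(tert-butyldimethylsilyloxy)heptadeca-8,14-dienyl]benzoate F6. Pd(PPh3)4 and morpholine (THF, rt) would remove the allyl group by π-allyl transfer to give resorcylic acid 21, which would be decarboxylated in toluene at 110 °C to 22 as in step 11.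

**Further compounds**
F1 | step 9 | (9Z,13S,15Z)-13-(tert-butyldimethylsilyloxy)octadeca-9,15-dien-1-ol | CC/C=C\C[C@@H](O[Si](C)(C)C(C)(C)C)CC/C=C\CCCCCCCCO
F2 | step 9 | (9Z,13S,15Z)-13-(tert-butyldimethylsilyloxy)octadeca-9,15-dienal | CC/C=C\C[C@@H](O[Si](C)(C)C(C)(C)C)CC/C=C\CCCCCCCC=O
F3 | step 9 | 6-[(12Z,16S,18Z)-16-(tert-butyldimethylsilyloxy)-4-hydroxy-2-oxohenicosa-12,18-dienyl]-2,2-dimethyl-4H-1,3-dioxin-4-one (both C4 epimers) | CC/C=C\C[C@@H](O[Si](C)(C)C(C)(C)C)CC/C=C\CCCCCCCC(O)CC(=O)CC1=CC(=O)OC(C)(C)O1
F4 | step 5 | tert-butyl{[(5S)-deca-1,7-diyn-5-yl]oxy}dimethylsilane | C#CCC[C@H](O[Si](C)(C)C(C)(C)C)CC#CCC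
F5 | step 5 | (13S)-13-(tert-butyldimethylsilyloxy)octadeca-9,15-diynoic acid | CCC#CC[C@@H](O[Si](C)(C)C(C)(C)C)CCC#CCCCCCCCC(=O)O
F6 | step 11 | prop-2-en-1-yl 2,4-dihydroxy-6-[(8Z,12S,14Z)-12-(tert-butyldimethylsilyloxy)heptadeca-8,14-dienyl]benzoate | CC/C=C\C[C@@H](O[Si](C)(C)C(C)(C)C)CC/C=C\CCCCCCCc1cc(O)cc(O)c1C(=O)OCC=C
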